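## Analysis of the target

Target 14 is a 2,3-dihydro-1-benzofuran in which ring A is the benzene ring and ring B the fused dihydrofuran (O1, C2, C3, C3a, C7a). Ring A is substituted in an unbroken row: C3a (the CH2 of ring B), C4 (methoxy), two free positions C5 and C6, C7 (the (E)-4-hydroxycinnamoyl ketone) and C7a (O1). The only stereocentre is C2, of R configuration, which carries the 2-hydroxypropan-2-yl group. No other stereocentre can relay information to C2, so a reagent or catalyst has to set it. The sensitive groups are the chalcone-type enone (a Michael acceptor and radical trap with an E alkene), the free phenol, and the tertiary alcohol, which dehydrates to an isopropenyl group under acid. The synthesis is hard for three reasons: the stereocentre is isolated, C5 and C7 are both activated by the two ring oxygens so a late electrophilic acylation is not position-safe, and the enone tolerates little of the chemistry the first two problems call for. The strategy uses the fact that C3 carries two hydrogens and no substituent while C2 is an oxygen-bound methine. The C2–C3 bond can therefore be formed when a carbene-type carbon at C3, derived from an aldehyde on C3a, alkylates the O–CH2 group of a 2-hydroxy-2-methylpropyl ether on C7a.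

## Retrosynthetic reasoning

**O–Si bond (14 from 13).** The phenol of the cinnamoyl unit is carried as a silyl ether so that no acidic O–H is present when the ketone is formed. The last step only has to remove silicon without touching the enone or the tertiary alcohol.

**C7–C(=O) bond (13 from 7 and 10).** This cut brings in the whole enone with one C–C bond, as late as possible. The enone would not survive the diazo compound 6 (dipolar cycloaddition, radical addition), and its ketone would compete with the aldehyde in the condensation that gives 5. C7 is therefore carried as bromine, which is inert in the key step and already sits at the correct position in phenol 1, so the regiochemistry of ring A is never in question. In the forward direction, bromide 7 has to become a C7 nucleophile (alkoxide 11, then aryllithium 12) that adds exactly once to the N-methoxy-N-methyl amide 10 at the carbonyl carbon.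

**Amide and silyl ether of the side piece (10 from 9 from 8).** Amide 10 comes from acid 8 by amide formation (9) and phenol silylation. The E alkene is bought with 8 and is never formed in the route.

**C2–C3 bond (7 from 6 from 5), the key disconnection.** Cutting O1–C2 instead would require a carbon chain on C3a with a separately made stereocentre. Cutting C2–C3 reduces ring B to two easy ortho substituents on a benzene ring: an aryl ether O–CH2 and a formyl-derived carbon. It also forms the ring and the stereocentre in the same event. The forward reaction must generate a carbene equivalent at C3 from tosylhydrazone 5 through diazo compound 6, abstract a hydrogen from the O–CH2 group, and close the five-membered ring with catalyst control of C2. The side chain is kept saturated and already hydroxylated because an allylic ether, though more activated, would be cyclopropanated by the same intermediate.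

**C=N bond (5 from 4).** The tosylhydrazone is the bench-stable precursor of the diazo compound and comes from aldehyde 4 by condensation.

**O–CH2 bond (4 from 2 and 3).** The phenoxide of 2 opens epoxide 3 at its unsubstituted carbon. This installs the ether and the tertiary alcohol in one step, with no protecting group.

**Aryl–CHO bond (2 from 1).** The formyl group must enter ortho to the phenol. In 1 one ortho position is blocked by bromine, so only the position between the hydroxyl and the methoxy group can react, which is the C3a of the target.

## Alternatives that were turned down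

**Alternative 1: Danheiser benzannulation of ring A.**
- Disconnection: ring A is cut into a four-carbon vinylketene piece (C5, C6, C7, C7a) and a two-carbon alkyne piece (C3a, C4).
- Forward key step: light converts methyl (2E)-5-diazo-4-oxopent-2-enoate A2 by a Wolff rearrangement into a vinylketene with the ester on its far carbon. This adds (2+2) to the methoxyalkyne (3S)-6-methoxy-2-methyl-2-[(triethylsilyl)oxy]hex-5-yn-3-yl methanesulfonate A3. Four-electron opening of the cyclobutenone, six-electron closure and tautomerisation give the phenol methyl 2-hydroxy-4-methoxy-3-[(2S)-2-(methanesulfonyloxy)-3-methyl-3-(triethylsilyloxy)butyl]benzoate A1. The phenoxide of A1 would then displace the mesylate with inversion to close ring B as R.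
- For: the substitution pattern of ring A is fixed by construction, and C2 comes from a preformed stereocentre transferred by a clean SN2 inversion. On both points it is more secure than the chosen route, which depends on site selectivity and on a catalyst-controlled ring closure.
- Against: it builds a benzene ring that can be bought with three of its four substituents in place. A3 needs its own asymmetric synthesis and is a labile ynol ether, A2 combines a diazo ketone with an acrylate in one molecule, and the mesylate must survive photolysis and a thermal pericyclic cascade. The C7 ester must still be converted into the cinnamoyl ketone.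
- Comparison: the step count is at least twice that of the chosen route. The chosen route spends its risk on one catalytic step that makes ring B and C2 together.

**Alternative 2: three-component carbonylative Heck reaction for the enone.**
- Disconnection: both C–C bonds at the carbonyl carbon, C7–C(=O) and C(=O)–Cα.
- Forward key step: zerovalent palladium, generated from Pd(OAc)2 and a bulky phosphine, inserts into the C–I bond of 2-[(2R)-7-iodo-4-methoxy-2,3-dihydro-1-benzofuran-2-yl]propan-2-ol A5. CO insertion gives the aroyl complex, which adds to 4-ethenylphenyl acetate A6; β-hydride elimination releases 4-[(E)-3-[(2R)-2-(2-hydroxypropan-2-yl)-4-methoxy-2,3-dihydro-1-benzofuran-7-yl]-3-oxoprop-1-en-1-yl]phenyl acetate A4. Acetate cleavage would give the target.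
- For: as an endgame it is more convergent than the chosen one. It needs no organolithium and no low temperature, tolerates the free tertiary alcohol, and gives the E alkene by its mechanism.
- Against: the key step forms no ring and no stereocentre, so A5 still has to be made by another asymmetric method. Direct Heck coupling without CO competes, CO pressure and an iodide are needed, and the enone product is itself an alkene that can react further.
- Comparison: it solves the easier half of the problem. The chosen strategy reaches the enone from bromide 7 in two steps as well, and its key step delivers what this one presupposes.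

**Alternative 3: allylic (3+2) annulation on cyclohexane-1,3-dione, arene formed late.**
- Disconnection: C3–C3a and O1–C2, with ring A in reduced form.
- Forward key step: cyclohexane-1,3-dione A8 reacts with dimethyl 2-methylbut-3-ene-1,2-diyl biscarbonate A9 under Pd2(dba)3 and the C2-symmetric bisphosphine made from trans-1,2-diaminocyclohexane and 2-(diphenylphosphino)benzoic acid. C-allylation at the unsubstituted allyl terminus is followed by a second ionisation and ligand-controlled attack of the enol oxygen on the internal allyl carbon, giving (2R)-2-(prop-1-en-2-yl)-3,5,6,7-tetrahydro-1-benzofuran-4(2H)-one A7.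
- For: it also makes ring B and C2 in one catalytic step, from very cheap materials. Its enantiocontrol rests on a broader body of precedent than the metalloradical step chosen here.
- Against: ring A must still be dehydrogenated and O-methylated in the presence of an isopropenyl group that reacts with halogenating and oxidising agents, and the isopropenyl group must be hydrated. The C7 acyl group must then be introduced on an arene in which C5 and C7 are both activated, with no halogen to direct it.
- Comparison: five or more steps follow its key step, against two in the chosen route, where the bromine of 1 fixes C7 from the start.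

Key step: step 4

Assumption: [Co(P*)] is the cobalt complex of the dianion of 5,15-bis(3,5-di-tert-butylphenyl)-10,20-bis[2,6-bis(2,2-dimethylcyclopropane-1-carboxamido)phenyl]porphyrin; the ligand is made from a single enantiomer of the amide, and the one that leads to the R product is assigned by a trial cyclisation.

## Route

Step 1
Reactants: 1 2-bromo-5-methoxyphenol
Product: 2 3-bromo-2-hydroxy-6-methoxybenzaldehyde
Conditions: MgCl2, Et3N, (CH2O)n, MeCN, reflux; then 1 M HCl
Reagents that add atoms: paraformaldehyde (formaldehyde unit), C=O
Why: Magnesium-mediated ortho-formylation of a phenol: the magnesium phenoxide delivers formaldehyde only to an ortho carbon, and a second formaldehyde accepts hydride to give the aldehyde. Bromine blocks one ortho position, so only the carbon between OH and OMe, which the methoxy group also activates, can react; the aryl bromide is inert.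

Step 2
Reactants: 2 3-bromo-2-hydroxy-6-methoxybenzaldehyde; 3 2,2-dimethyloxirane
Product: 4 3-bromo-2-(2-hydroxy-2-methylpropoxy)-6-methoxybenzaldehyde
Conditions: K2CO3, DMF, 100 °C, sealed tube
Reagents that add atoms: none
Why: SN2 opening of the epoxide by the phenoxide at the unsubstituted CH2 gives the ether and the tertiary alcohol in one step. The aldehyde has no α-hydrogen and tolerates carbonate in DMF.

Step 3
Reactants: 4 3-bromo-2-(2-hydroxy-2-methylpropoxy)-6-methoxybenzaldehyde
Product: 5 N'-[(E)-[3-bromo-2-(2-hydroxy-2-methylpropoxy)-6-methoxyphenyl]methylidene]-4-methylbenzenesulfonohydrazide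
Conditions: TsNHNH2, MeOH, 50 °C
Reagents that add atoms: 4-methylbenzenesulfonohydrazide, Cc1ccc(cc1)S(=O)(=O)NN
Why: Hydrazone condensation of an aldehyde, which proceeds even with two ortho substituents and gives the E isomer. The tertiary alcohol and the aryl bromide do not take part.

Step 4
Reactants: 5 N'-[(E)-[3-bromo-2-(2-hydroxy-2-methylpropoxy)-6-methoxyphenyl]methylidene]-4-methylbenzenesulfonohydrazide
Product: 7 2-[(2R)-7-bromo-4-methoxy-2,3-dihydro-1-benzofuran-2-yl]propan-2-ol, via aryldiazomethane 6 (not isolated)
Conditions: [Co(P*)] (2 mol%, its enantiomer chosen for the R product), Cs2CO3 (2 equiv), toluene, 40 °C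
Reagents that add atoms: none
Why: Cs2CO3 removes the N–H proton of 5 and the salt loses p-toluenesulfinate (Bamford–Stevens) to give diazo compound 6 at a low stationary concentration; the divalent cobalt porphyrin takes up 6 with loss of N2 and becomes a trivalent-cobalt-bound benzylic radical at the future C3. This radical removes a hydrogen atom from the O–CH2 group through a six-membered transition state (1,5-hydrogen atom transfer). The resulting α-oxyalkyl radical at the future C2 attacks the cobalt-bound carbon and expels the divalent cobalt catalyst, a 5-exo-tet radical substitution that forms C2–C3 and closes ring B. The closest known reaction type is the enantioselective cobalt metalloradical 1,5-C–H alkylation with diazomethanes generated from tosylhydrazones, which gives indolines, pyrrolidines and related five-membered rings, together with donor-carbene insertion into ether O–CH bonds, which gives 2,3-dihydrobenzofurans. The C2 radical is planar and is held in the chiral cavity lined by the amide N–H groups of the ligand, so the ligand decides which face bonds to C3 and thereby sets C2 as R in the ring-closing step. The step needs site selectivity for the O–CH2 over the C4 methoxy group: the alkoxy chain is flanked by bromine and by the carbene carbon and is therefore twisted out of the ring plane towards the radical, and its secondary C–H bond is the weaker one, whereas the methoxy group has one free ortho neighbour and lies in the plane with its methyl turned away. It also needs chemoselectivity: the carbon-centred metalloradical is not electrophilic enough to insert into the tertiary O–H, there is no alkene to cyclopropanate, and the aryl bromide is inert to this radical chemistry.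

Step 5
Reactants: 8 (2E)-3-(4-hydroxyphenyl)prop-2-enoic acid
Product: 9 (2E)-3-(4-hydroxyphenyl)-N-methoxy-N-methylprop-2-enamide
Conditions: MeNH(OMe)·HCl, EDC·HCl, HOBt, iPr2NEt, DMF, 0 °C to rt
Reagents that add atoms: N,O-dimethylhydroxylamine hydrochloride, CNOC.Cl
Why: Carbodiimide amide coupling through the hydroxybenzotriazole active ester. The amine outcompetes the phenol, and any aryl ester that forms is itself aminolysed; the E alkene is untouched.

Step 6
Reactants: 9 (2E)-3-(4-hydroxyphenyl)-N-methoxy-N-methylprop-2-enamide
Product: 10 (2E)-3-{4-[(tert-butyldimethylsilyl)oxy]phenyl}-N-methoxy-N-methylprop-2-enamide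
Conditions: TBSCl, imidazole, DMF, rt
Reagents that add atoms: tert-butyldimethylsilyl chloride, CC(C)(C)[Si](C)(C)Cl
Why: Standard silylation of a phenol. It removes the only acidic hydrogen of the acyl donor, so no aryllithium is lost to protonation in step 7.

Step 7
Reactants: 7 2-[(2R)-7-bromo-4-methoxy-2,3-dihydro-1-benzofuran-2-yl]propan-2-ol; 10 (2E)-3-{4-[(tert-butyldimethylsilyl)oxy]phenyl}-N-methoxy-N-methylprop-2-enamide
Product: 13 (2E)-3-{4-[(tert-butyldimethylsilyl)oxy]phenyl}-1-[(2R)-2-(2-hydroxypropan-2-yl)-4-methoxy-2,3-dihydro-1-benzofuran-7-yl]prop-2-en-1-one, via lithium alkoxide 11 (not isolated), via aryllithium 12 (not isolated)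
Conditions: MeLi (1 equiv), THF, −78 °C; t-BuLi (2 equiv), −78 °C; 10, −78 to 0 °C; aq NH4Cl
Reagents that add atoms: none
Why: MeLi deprotonates the tertiary alcohol without exchanging the aryl bromide at −78 °C, so the aryllithium formed next by bromine–lithium exchange is not quenched. The C7 aryllithium, stabilised by the neighbouring ring oxygen, adds once to the N-methoxy-N-methyl amide because the chelated tetrahedral adduct persists until work-up (Weinreb ketone synthesis). Hard aryllithiums attack the amide carbonyl and not the β-carbon, so the E enone arrives intact; C2 is an ether carbon without an acidic hydrogen and is not affected.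

Step 8
Reactants: 13 (2E)-3-{4-[(tert-butyldimethylsilyl)oxy]phenyl}-1-[(2R)-2-(2-hydroxypropan-2-yl)-4-methoxy-2,3-dihydro-1-benzofuran-7-yl]prop-2-en-1-one
Product: 14 (2E)-1-[(2R)-2-(2-hydroxypropan-2-yl)-4-methoxy-2,3-dihydro-1-benzofuran-7-yl]-3-(4-hydroxyphenyl)prop-2-en-1-one
Conditions: TBAF, AcOH, THF, 0 °C
Reagents that add atoms: none
Why: Fluoride cleaves the aryl silyl ether, and acetic acid protonates the phenoxide so that no strong base meets the enone. The ketone has an ether and not a hydroxyl in its ortho position, so no oxa-Michael ring closure can follow, and the tertiary alcohol is inert.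

## Compound list

1 | 2-bromo-5-methoxyphenol | COc1ccc(Br)c(O)c1 | starting material
2 | 3-bromo-2-hydroxy-6-methoxybenzaldehyde | COc1ccc(Br)c(O)c1C=O | intermediate
3 | 2,2-dimethyloxirane | CC1(C)CO1 | starting material
4 | 3-bromo-2-(2-hydroxy-2-methylpropoxy)-6-methoxybenzaldehyde | COc1ccc(Br)c(OCC(C)(C)O)c1C=O | intermediate
5 | N'-[(E)-[3-bromo-2-(2-hydroxy-2-methylpropoxy)-6-methoxyphenyl]methylidene]-4-methylbenzenesulfonohydrazide | Cc1ccc(S(=O)(=O)N/N=C/c2c(OC)ccc(Br)c2OCC(C)(C)O)cc1 | intermediate
6 | 1-[6-bromo-2-(diazomethyl)-3-methoxyphenoxy]-2-methylpropan-2-ol | COc1ccc(Br)c(OCC(C)(C)O)c1C=[N+]=[N-] | intermediate (not isolated)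
7 | 2-[(2R)-7-bromo-4-methoxy-2,3-dihydro-1-benzofuran-2-yl]propan-2-ol | COc1ccc(Br)c2c1C[C@H](C(C)(C)O)O2 | intermediate
8 | (2E)-3-(4-hydroxyphenyl)prop-2-enoic acid | O=C(O)/C=C/c1ccc(O)cc1 | starting material
9 | (2E)-3-(4-hydroxyphenyl)-N-methoxy-N-methylprop-2-enamide | CON(C)C(=O)/C=C/c1ccc(O)cc1 | intermediate
10 | (2E)-3-{4-[(tert-butyldimethylsilyl)oxy]phenyl}-N-methoxy-N-methylprop-2-enamide | CON(C)C(=O)/C=C/c1ccc(O[Si](C)(C)C(C)(C)C)cc1 | intermediate
11 | lithium 2-[(2R)-7-bromo-4-methoxy-2,3-dihydro-1-benzofuran-2-yl]propan-2-olate | COc1ccc(Br)c2c1C[C@H](C(C)(C)O[Li])O2 | intermediate (not isolated)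
12 | lithium 2-[(2R)-7-lithio-4-methoxy-2,3-dihydro-1-benzofuran-2-yl]propan-2-olate | COc1ccc([Li])c2c1C[C@H](C(C)(C)O[Li])O2 | intermediate (not isolated)
13 | (2E)-3-{4-[(tert-butyldimethylsilyl)oxy]phenyl}-1-[(2R)-2-(2-hydroxypropan-2-yl)-4-methoxy-2,3-dihydro-1-benzofuran-7-yl]prop-2-en-1-one | COc1ccc(C(=O)/C=C/c2ccc(O[Si](C)(C)C(C)(C)C)cc2)c2c1C[C@H](C(C)(C)O)O2 | intermediate
14 | (2E)-1-[(2R)-2-(2-hydroxypropan-2-yl)-4-methoxy-2,3-dihydro-1-benzofuran-7-yl]-3-(4-hydroxyphenyl)prop-2-en-1-one | COc1ccc(C(=O)/C=C/c2ccc(O)cc2)c2c1C[C@H](C(C)(C)O)O2 | target

## Step count and least certain steps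

Total: 8 steps. Longest linear sequence: 6 steps (steps 1, 2, 3, 4, 7, 8); steps 5 and 6 prepare the acyl donor.

**Step 4 (key step).** The O–CH2 group is neither benzylic nor allylic and sits next to a fully substituted carbon, so hydrogen abstraction may be too slow. Carbene dimerisation to the azine or stilbene, abstraction from the C4 methoxy group, or ring closure with poor facial selectivity could then take over.

Fallback (sets out from 1, returns at 7): ring B is closed at O1–C2 by known chemistry.
- Phenol 1 is O-allylated with methyl 2-methylbut-3-en-2-yl carbonate under Pd(PPh3)4 catalysis to give 1-bromo-4-methoxy-2-[(2-methylbut-3-en-2-yl)oxy]benzene F1.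
- Aromatic Claisen rearrangement of F1 (N,N-diethylaniline, heat) can only end at the one free ortho position and gives 6-bromo-3-methoxy-2-(3-methylbut-2-en-1-yl)phenol F2.
- Silylation (TBSCl, imidazole) gives tert-butyl[6-bromo-3-methoxy-2-(3-methylbut-2-en-1-yl)phenoxy]dimethylsilane F3.
- Shi epoxidation (Oxone, K2CO3 buffer, MeCN–dimethoxymethane, 0 °C) uses the L-series ketone catalyst 1,2:4,5-di-O-isopropylidene-β-L-erythro-2,3-hexodiulo-2,6-pyranose, chosen by the spiro transition-state model to give the S epoxide. The product is tert-butyl[6-bromo-2-{[(2S)-3,3-dimethyloxiran-2-yl]methyl}-3-methoxyphenoxy]dimethylsilane F4.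
- TBAF in THF frees the phenoxide, which opens the epoxide at its secondary carbon in a 5-exo-tet closure with inversion. This gives 7 with C2 as R.

**Step 7.** The aryllithium may be protonated if alkoxide formation is incomplete, and some conjugate addition to the cinnamoyl amide may compete with attack at the carbonyl.

Fallback (sets out from 7, returns at 14): the ketone is built without an organolithium, and the alkene is formed by condensation.
- Stille coupling of 7 with tributyl(1-ethoxyethenyl)stannane (Pd(PPh3)4, toluene, 100 °C) gives 2-[(2R)-7-(1-ethoxyethenyl)-4-methoxy-2,3-dihydro-1-benzofuran-2-yl]propan-2-ol F5.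
- Brief hydrolysis (1 M HCl, THF, rt) gives 1-[(2R)-2-(2-hydroxypropan-2-yl)-4-methoxy-2,3-dihydro-1-benzofuran-7-yl]ethan-1-one F6.
- Claisen–Schmidt condensation of F6 with 4-hydroxybenzaldehyde (excess KOH, EtOH, rt) gives the E enone 14 directly.

**Step 1.** Attack at the only free ortho position, which is crowded by the methoxy group, may be slow, so that the phenol is recovered or condenses with formaldehyde to diarylmethanes.

Fallback (sets out from 1, returns at 2): boron-templated ortho-hydroxymethylation followed by oxidation.
- Phenol 1 with PhB(OH)2, (CH2O)n and catalytic propanoic acid in refluxing toluene with water removal gives 8-bromo-5-methoxy-2-phenyl-4H-1,3,2-benzodioxaborinine F7.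
- Transesterification with propane-1,3-diol releases 6-bromo-2-(hydroxymethyl)-3-methoxyphenol F8.
- MnO2 in CH2Cl2 oxidises the benzylic alcohol to aldehyde 2.

**Step 2.** The phenoxide is hydrogen-bonded to the aldehyde and flanked by bromine, so epoxide opening may be slow, and long heating in base may degrade the aldehyde.

Fallback (sets out from 2, returns at 4): alkylation with a reactive allylic halide, then hydration.
- Phenol 2 with 3-chloro-2-methylprop-1-ene (K2CO3, KI, DMF, 60 °C) gives 3-bromo-6-methoxy-2-[(2-methylprop-2-en-1-yl)oxy]benzaldehyde F9.
- Oxymercuration–demercuration (Hg(OAc)2, THF–H2O; then NaBH4, NaOH) hydrates the alkene in the Markovnikov sense and also reduces the aldehyde, giving 1-[6-bromo-2-(hydroxymethyl)-3-methoxyphenoxy]-2-methylpropan-2-ol F10.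
- MnO2 in CH2Cl2 reoxidises only the benzylic alcohol and gives 4.

## Further compounds

F1 | step 4 | 1-bromo-4-methoxy-2-[(2-methylbut-3-en-2-yl)oxy]benzene | COc1ccc(Br)c(OC(C)(C)C=C)c1
F2 | step 4 | 6-bromo-3-methoxy-2-(3-methylbut-2-en-1-yl)phenol | COc1ccc(Br)c(O)c1CC=C(C)C
F3 | step 4 | tert-butyl[6-bromo-3-methoxy-2-(3-methylbut-2-en-1-yl)phenoxy]dimethylsilane | COc1ccc(Br)c(O[Si](C)(C)C(C)(C)C)c1CC=C(C)C
F4 | step 4 | tert-butyl[6-bromo-2-{[(2S)-3,3-dimethyloxiran-2-yl]methyl}-3-methoxyphenoxy]dimethylsilane | COc1ccc(Br)c(O[Si](C)(C)C(C)(C)C)c1C[C@@H]1OC1(C)C
F5 | step 7 | 2-[(2R)-7-(1-ethoxyethenyl)-4-methoxy-2,3-dihydro-1-benzofuran-2-yl]propan-2-ol | COc1ccc(C(=C)OCC)c2c1C[C@H](C(C)(C)O)O2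
F6 | step 7 | 1-[(2R)-2-(2-hydroxypropan-2-yl)-4-methoxy-2,3-dihydro-1-benzofuran-7-yl]ethan-1-one | COc1ccc(C(C)=O)c2c1C[C@H](C(C)(C)O)O2
F7 | step 1 | 8-bromo-5-methoxy-2-phenyl-4H-1,3,2-benzodioxaborinine | COc1ccc(Br)c2OB(c3ccccc3)OCc12
F8 | step 1 | 6-bromo-2-(hydroxymethyl)-3-methoxyphenol | COc1ccc(Br)c(O)c1CO
F9 | step 2 | 3-bromo-6-methoxy-2-[(2-methylprop-2-en-1-yl)oxy]benzaldehyde | COc1ccc(Br)c(OCC(C)=C)c1C=O
F10 | step 2 | 1-[6-bromo-2-(hydroxymethyl)-3-methoxyphenoxy]-2-methylpropan-2-ol | COc1ccc(Br)c(OCC(C)(C)O)c1CO
A1 | alternative 1 | methyl 2-hydroxy-4-methoxy-3-[(2S)-2-(methanesulfonyloxy)-3-methyl-3-(triethylsilyloxy)butyl]benzoate | COC(=O)c1ccc(OC)c(C[C@H](OS(C)(=O)=O)C(C)(C)O[Si](CC)(CC)CC)c1O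
A2 | alternative 1 | methyl (2E)-5-diazo-4-oxopent-2-enoate | COC(=O)/C=C/C(=O)C=[N+]=[N-]
A3 | alternative 1 | (3S)-6-methoxy-2-methyl-2-[(triethylsilyl)oxy]hex-5-yn-3-yl methanesulfonate | COC#CC[C@H](OS(C)(=O)=O)C(C)(C)O[Si](CC)(CC)CC
A4 | alternative 2 | 4-[(E)-3-[(2R)-2-(2-hydroxypropan-2-yl)-4-methoxy-2,3-dihydro-1-benzofuran-7-yl]-3-oxoprop-1-en-1-yl]phenyl acetate | COc1ccc(C(=O)/C=C/c2ccc(OC(C)=O)cc2)c2c1C[C@H](C(C)(C)O)O2
A5 | alternative 2 | 2-[(2R)-7-iodo-4-methoxy-2,3-dihydro-1-benzofuran-2-yl]propan-2-ol | COc1ccc(I)c2c1C[C@H](C(C)(C)O)O2
A6 | alternative 2 | 4-ethenylphenyl acetate | CC(=O)Oc1ccc(C=C)cc1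
A7 | alternative 3 | (2R)-2-(prop-1-en-2-yl)-3,5,6,7-tetrahydro-1-benzofuran-4(2H)-one | O=C1CCCC2=C1C[C@H](C(C)=C)O2
A8 | alternative 3 | cyclohexane-1,3-dione | O=C1CCCC(=O)C1
A9 | alternative 3 | dimethyl 2-methylbut-3-ene-1,2-diyl biscarbonate | COC(=O)OCC(C)(OC(=O)OC)C=C
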